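**Plan**
- Retrosynthesis: ring C is opened at O1–C2 and C2–C3 (C2 is a one-carbon unit from DMF dimethyl acetal); the deoxybenzoin is cut at C3–C4 (benzyl Grignard reagent plus Weinreb amide); ring A is cut at C5–C6 and C8–C8a.
- Enabling feature: in ring A the oxygenated C7 sits between the two prenylated carbons C6 and C8. This locally symmetric C6–C7–C8 unit maps onto the α-carbon, carbonyl and α′-carbon of a symmetric bis(homoprenyl) ketone acting as a 1,3-dinucleophile; C5, C4a, C8a and the future C4 come from diethyl ethoxymethylenemalonate.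
- Forward order: diethyl 3-oxopentanedioate is prenylated once at each flanking carbon in two successive alkylations, dealkoxycarbonylation gives the ketone, a [3+3] Michael–Claisen benzannulation builds ring A, ring B arrives intact as a benzyl nucleophile, and ring C is closed last.
- Stereochemistry: the target has no stereocentre and its alkenes carry no geometry; transient stereocentres and the enaminone geometry are erased on the way.

Key step: step 4

Assumption: 4-(methoxymethoxy)benzyl chloride is taken as a purchasable reagent to be used fresh. Isoflavone numbering (O1, C2 to C8a, rings A, B, C) is used for the target, benzoate numbering for the ring A esters, and prenyl means 3-methylbut-2-en-1-yl.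

**Step 1**
Reactants: 1 diethyl 3-oxopentanedioate; 2 prenyl bromide (1-bromo-3-methylbut-2-ene)
Product: 3 diethyl 2-(3-methylbut-2-en-1-yl)-3-oxopentanedioate (racemic)
Conditions: NaOEt (1.0 equiv), EtOH, 0 °C; then 2 (1.0 equiv), 0 °C to rt
Reagents that add atoms: none
Why: SN2 C-alkylation of the sodium enolate of the β-keto ester (acetoacetic-ester-type alkylation) with the reactive allylic bromide, in which one equivalent each of base and halide should hold the reaction at the mono-prenyl stage; the new stereocentre forms racemic and is erased in step 3.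

**Step 2**
Reactants: 3 diethyl 2-(3-methylbut-2-en-1-yl)-3-oxopentanedioate; 2 prenyl bromide (1-bromo-3-methylbut-2-ene)
Product: 4 diethyl 2,4-bis(3-methylbut-2-en-1-yl)-3-oxopentanedioate (mixture of meso and racemic diastereomers)
Conditions: NaOEt (1.0 equiv), EtOH, 0 °C; then 2 (1.05 equiv), rt to 45 °C
Reagents that add atoms: none
Why: Second acetoacetic-ester-type SN2 alkylation, in which the unsubstituted C4 methylene of 3 is the more acidic and less hindered site, so the second prenyl group should enter there and not at the already substituted C2; the two stereocentres form unselectively and are erased in step 3.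

**Step 3**
Reactants: 4 diethyl 2,4-bis(3-methylbut-2-en-1-yl)-3-oxopentanedioate
Product: 5 2,10-dimethylundeca-2,9-dien-6-one
Conditions: LiCl, H2O, DMSO, 150 °C
Reagents that add atoms: none
Why: Krapcho-type dealkoxycarbonylation of a β-keto ester under neutral conditions should remove both ester groups, and with them both stereocentres, without exposing the trisubstituted alkenes to acid.

**Step 4**
Reactants: 5 2,10-dimethylundeca-2,9-dien-6-one; 6 diethyl 2-(ethoxymethylene)malonate
Product: 9 ethyl 2,4-dihydroxy-3,5-bis(3-methylbut-2-en-1-yl)benzoate, via alkylidenemalonate adduct 7 (not isolated), via 2-pyranone reservoir 8 (not isolated)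
Conditions: NaOEt (3 equiv), EtOH, rt, slow addition of 6 (1.0 equiv); then reflux; AcOH, 0 °C
Reagents that add atoms: none
Why: Proposed new method: ethoxide enolises the symmetric ketone 5, one α-carbon adds to the ethoxymethylene carbon of 6 and ethoxide is expelled (addition–elimination) to give 7 as its sodium dienolate, whose formation drives the first C–C bond (C5–C6) as in the Claisen condensations of plain ketones with oxalate or formate esters. Proton exchange in ethanol then makes the α′-enolate available, which attacks the cis-disposed ester carbonyl in a 6-exo-trig Claisen closure (C8–C8a), and loss of ethoxide followed by two enolisations should give ring A as the sodium phenoxide of 9. The closest known reaction types are the [3+3] Michael–Claisen condensations of activated acetone-type 1,3-dinucleophiles such as 3-oxopentanedioates with alkoxymethylenemalonates and the NaOEt-mediated double Claisen annulation of simple dialkyl ketones with diethyl oxalate to cyclopentane-1,2,4-triones, in which an unactivated α′-carbon also closes onto an ester; an unactivated dialkyl ketone has not been shown to give a resorcylate with 6. No stereocentre is formed. The selectivity needed is ring closure through carbon instead of the enolate oxygen: the 2-pyranone 8 from O-acylation can be reopened by ethoxide, whereas aromatisation after C-acylation is irreversible, so the equilibrating mixture should drain to 9. Because 5 and 6 are both symmetric, neither the site of the first attack nor the alkene geometry of 7 poses a choice, and 1:1 stoichiometry limits a second condensation at the α′-carbon.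

**Step 5**
Reactants: 9 ethyl 2,4-dihydroxy-3,5-bis(3-methylbut-2-en-1-yl)benzoate
Product: 10 ethyl 2,4-bis(methoxymethoxy)-3,5-bis(3-methylbut-2-en-1-yl)benzoate
Conditions: NaH (2.5 equiv), MOMCl (2.5 equiv), DMF, 0 °C to rt
Reagents that add atoms: chloromethyl methyl ether (MOMCl), COCCl
Why: Williamson-type O-alkylation of both sodium phenoxides, in which NaH breaks the hydrogen bond of the ester-chelated C2 hydroxyl so that both phenols should be masked for the organomagnesium steps.

**Step 6**
Reactants: 10 ethyl 2,4-bis(methoxymethoxy)-3,5-bis(3-methylbut-2-en-1-yl)benzoate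
Product: 11 N-methoxy-N-methyl-2,4-bis(methoxymethoxy)-3,5-bis(3-methylbut-2-en-1-yl)benzamide
Conditions: MeNH(OMe)·HCl (3 equiv), iPrMgCl (6 equiv), THF, −15 °C to rt
Reagents that add atoms: N,O-dimethylhydroxylamine hydrochloride, CNOC.Cl
Why: Weinreb amide formation by direct aminolysis of the ester with the chloromagnesium amide of N,O-dimethylhydroxylamine, a method that tolerates MOM ethers and isolated alkenes.

**Step 7**
Reactants: 11 N-methoxy-N-methyl-2,4-bis(methoxymethoxy)-3,5-bis(3-methylbut-2-en-1-yl)benzamide; 12 4-(methoxymethoxy)benzyl chloride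
Product: 14 1-[2,4-bis(methoxymethoxy)-3,5-bis(3-methylbut-2-en-1-yl)phenyl]-2-[4-(methoxymethoxy)phenyl]ethan-1-one, via benzylmagnesium chloride 13 (not isolated)
Conditions: 12, Mg turnings (excess), I2 (cat.), THF, 0 °C, slow addition; then 11, THF, 0 °C to rt; aq. NH4Cl
Reagents that add atoms: none
Why: Weinreb ketone synthesis, in which the benzylic Grignard reagent adds once and the magnesium-chelated tetrahedral intermediate holds until work-up, so the deoxybenzoin should form without over-addition, while slow addition of 12 to excess magnesium in the cold restrains Wurtz coupling.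

**Step 8**
Reactants: 14 1-[2,4-bis(methoxymethoxy)-3,5-bis(3-methylbut-2-en-1-yl)phenyl]-2-[4-(methoxymethoxy)phenyl]ethan-1-one
Product: 15 1-[2,4-bis(methoxymethoxy)-3,5-bis(3-methylbut-2-en-1-yl)phenyl]-3-(dimethylamino)-2-[4-(methoxymethoxy)phenyl]prop-2-en-1-one (alkene geometry not fixed; both isomers converge)
Conditions: Me2NCH(OMe)2, toluene, 100 °C
Reagents that add atoms: N,N-dimethylformamide dimethyl acetal, COC(OC)N(C)C
Why: Enaminone formation by condensation of the acidic benzylic methylene of the deoxybenzoin with DMF dimethyl acetal should introduce the carbon that becomes C2, and the alkene geometry is lost on ring closure.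

**Step 9**
Reactants: 15 1-[2,4-bis(methoxymethoxy)-3,5-bis(3-methylbut-2-en-1-yl)phenyl]-3-(dimethylamino)-2-[4-(methoxymethoxy)phenyl]prop-2-en-1-one
Product: 17 7-hydroxy-3-(4-hydroxyphenyl)-6,8-bis(3-methylbut-2-en-1-yl)-4H-chromen-4-one (target), via bis-MOM isoflavone 16 (not isolated)
Conditions: 3 M aq. HCl, MeOH, 45 °C; NaHCO3 work-up
Reagents that add atoms: none
Why: Acid-mediated acetal cleavage frees the carbonyl-flanked phenol, which adds to the protonated enaminone and expels dimethylamine (addition–elimination chromone closure), and the remaining two MOM ethers should fall in the same pot, dilute HCl in methanol at moderate temperature being the usual regime that spares ortho-prenyl phenols from chroman formation.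

**Compound list**
1 | diethyl 3-oxopentanedioate | CCOC(=O)CC(=O)CC(=O)OCC | starting material
2 | prenyl bromide (1-bromo-3-methylbut-2-ene) | CC(C)=CCBr | starting material
3 | diethyl 2-(3-methylbut-2-en-1-yl)-3-oxopentanedioate (racemic) | CCOC(=O)CC(=O)C(CC=C(C)C)C(=O)OCC | intermediate
4 | diethyl 2,4-bis(3-methylbut-2-en-1-yl)-3-oxopentanedioate (diastereomer mixture) | CCOC(=O)C(CC=C(C)C)C(=O)C(CC=C(C)C)C(=O)OCC | intermediate
5 | 2,10-dimethylundeca-2,9-dien-6-one | CC(C)=CCCC(=O)CCC=C(C)C | intermediate
6 | diethyl 2-(ethoxymethylene)malonate | CCOC=C(C(=O)OCC)C(=O)OCC | starting material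
7 | diethyl 2-[7-methyl-2-(3-methylbut-2-en-1-yl)-3-oxooct-6-en-1-ylidene]malonate (racemic; present as its sodium dienolate) | CCOC(=O)C(=CC(CC=C(C)C)C(=O)CCC=C(C)C)C(=O)OCC | intermediate (not isolated)
8 | ethyl 5-(3-methylbut-2-en-1-yl)-6-(4-methylpent-3-en-1-yl)-2-oxo-2H-pyran-3-carboxylate | CCOC(=O)c1cc(CC=C(C)C)c(CCC=C(C)C)oc1=O | intermediate (reversible reservoir, not isolated)
9 | ethyl 2,4-dihydroxy-3,5-bis(3-methylbut-2-en-1-yl)benzoate | CCOC(=O)c1cc(CC=C(C)C)c(O)c(CC=C(C)C)c1O | intermediate
10 | ethyl 2,4-bis(methoxymethoxy)-3,5-bis(3-methylbut-2-en-1-yl)benzoate | CCOC(=O)c1cc(CC=C(C)C)c(OCOC)c(CC=C(C)C)c1OCOC | intermediate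
11 | N-methoxy-N-methyl-2,4-bis(methoxymethoxy)-3,5-bis(3-methylbut-2-en-1-yl)benzamide | CON(C)C(=O)c1cc(CC=C(C)C)c(OCOC)c(CC=C(C)C)c1OCOC | intermediate
12 | 4-(methoxymethoxy)benzyl chloride | COCOc1ccc(CCl)cc1 | starting material
13 | [4-(methoxymethoxy)benzyl]magnesium chloride | COCOc1ccc(C[Mg]Cl)cc1 | intermediate (not isolated)
14 | 1-[2,4-bis(methoxymethoxy)-3,5-bis(3-methylbut-2-en-1-yl)phenyl]-2-[4-(methoxymethoxy)phenyl]ethan-1-one | COCOc1ccc(CC(=O)c2cc(CC=C(C)C)c(OCOC)c(CC=C(C)C)c2OCOC)cc1 | intermediate
15 | 1-[2,4-bis(methoxymethoxy)-3,5-bis(3-methylbut-2-en-1-yl)phenyl]-3-(dimethylamino)-2-[4-(methoxymethoxy)phenyl]prop-2-en-1-one (geometry not fixed) | COCOc1ccc(C(=CN(C)C)C(=O)c2cc(CC=C(C)C)c(OCOC)c(CC=C(C)C)c2OCOC)cc1 | intermediate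
16 | 7-(methoxymethoxy)-3-[4-(methoxymethoxy)phenyl]-6,8-bis(3-methylbut-2-en-1-yl)-4H-chromen-4-one | COCOc1ccc(-c2coc3c(CC=C(C)C)c(OCOC)c(CC=C(C)C)cc3c2=O)cc1 | intermediate (not isolated)
17 | 7-hydroxy-3-(4-hydroxyphenyl)-6,8-bis(3-methylbut-2-en-1-yl)-4H-chromen-4-one | CC(C)=CCc1cc2c(=O)c(-c3ccc(O)cc3)coc2c(CC=C(C)C)c1O | target

**Totals**
Total step count: 9. Longest linear sequence: 9 steps (1 to 17).

**Steps most likely to fail**

1. Step 4 (proposed new method). The annulation may stall after the first C–C bond: the sodium dienolate of 7, or the 2-pyranone 8 in equilibrium with it, may not enolise at the α′-carbon fast enough under ethoxide, so closure through carbon never overtakes ethanolysis and retro-condensation at reflux.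
 The fallback uses known reactions only, sets out from prenyl bromide 2 and rejoins the route at 10. Treatment of 2 with Bu3SnLi (from Bu3SnH and LDA, THF, −78 °C) should give tributyl(3-methylbut-2-en-1-yl)stannane F1. Purchased ethyl 2,4-dihydroxybenzoate F2 is iodinated at both activated positions (N-iodosuccinimide, TsOH cat., MeCN, rt) to ethyl 2,4-dihydroxy-3,5-diiodobenzoate F3, which is protected (NaH, MOMCl, DMF) as ethyl 3,5-diiodo-2,4-bis(methoxymethoxy)benzoate F4. A double Stille coupling of F4 with F1 (Pd(PPh3)4, LiCl, DMF, 90 °C) should then deliver 10 with both prenyl groups linear.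

2. Step 7. Wurtz homocoupling during magnesium insertion into the electron-rich benzylic chloride, together with slow addition to the ortho-substituted amide, may starve the reaction of nucleophile.
 The fallback sets out from Weinreb amide 11 and rejoins at 14. MeMgBr (THF, 0 °C) should give the methyl ketone 1-[2,4-bis(methoxymethoxy)-3,5-bis(3-methylbut-2-en-1-yl)phenyl]ethan-1-one F5. The enolate of this ketone is then arylated with purchased 1-bromo-4-(methoxymethoxy)benzene F6 under palladium catalysis (Pd2(dba)3, Xantphos, NaOtBu, toluene, 80 °C; ketone α-arylation) to give 14.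

3. Step 9. Once the C7 hydroxyl is freed, acid-catalysed addition of this phenol to a flanking prenyl double bond (chroman formation), or addition of methanol to the alkenes, may compete with acetal cleavage and ring closure.
 The fallback changes the protecting-group plan so that O7 stays masked during the acid step; it sets out from 9 and rejoins at the target 17. Selective O-allylation of the C4 hydroxyl, which is not hydrogen-bonded to the ester (allyl bromide, K2CO3, acetone, reflux), should give ethyl 2-hydroxy-3,5-bis(3-methylbut-2-en-1-yl)-4-(prop-2-en-1-yloxy)benzoate F7. The chelated C2 hydroxyl is then capped (NaH, MOMCl, DMF) to give ethyl 2-(methoxymethoxy)-3,5-bis(3-methylbut-2-en-1-yl)-4-(prop-2-en-1-yloxy)benzoate F8. The operations of steps 6 to 8 are repeated: aminolysis should give N-methoxy-2-(methoxymethoxy)-N-methyl-3,5-bis(3-methylbut-2-en-1-yl)-4-(prop-2-en-1-yloxy)benzamide F9, Grignard reagent 13 should convert it into the deoxybenzoin 2-[4-(methoxymethoxy)phenyl]-1-[2-(methoxymethoxy)-3,5-bis(3-methylbut-2-en-1-yl)-4-(prop-2-en-1-yloxy)phenyl]ethan-1-one F10, and DMF dimethyl acetal should give the enaminone 3-(dimethylamino)-2-[4-(methoxymethoxy)phenyl]-1-[2-(methoxymethoxy)-3,5-bis(3-methylbut-2-en-1-yl)-4-(prop-2-en-1-yloxy)phenyl]prop-2-en-1-one F11. HCl in methanol then removes the two MOM groups and closes ring C while the allyl ether keeps the C7 oxygen from cyclising onto either flanking prenyl group, giving 3-(4-hydroxyphenyl)-6,8-bis(3-methylbut-2-en-1-yl)-7-(prop-2-en-1-yloxy)-4H-chromen-4-one F12. Allyl transfer to morpholine catalysed by Pd(PPh3)4 (THF, rt; Tsuji–Trost deallylation) should free the C7 hydroxyl under neutral conditions and give 17.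

**Further compounds**
F1 | step 4 | tributyl(3-methylbut-2-en-1-yl)stannane | CCCC[Sn](CCCC)(CCCC)CC=C(C)C
F2 | step 4 | ethyl 2,4-dihydroxybenzoate | CCOC(=O)c1ccc(O)cc1O
F3 | step 4 | ethyl 2,4-dihydroxy-3,5-diiodobenzoate | CCOC(=O)c1cc(I)c(O)c(I)c1O
F4 | step 4 | ethyl 3,5-diiodo-2,4-bis(methoxymethoxy)benzoate | CCOC(=O)c1cc(I)c(OCOC)c(I)c1OCOC
F5 | step 7 | 1-[2,4-bis(methoxymethoxy)-3,5-bis(3-methylbut-2-en-1-yl)phenyl]ethan-1-one | CC(=O)c1cc(CC=C(C)C)c(OCOC)c(CC=C(C)C)c1OCOC
F6 | step 7 | 1-bromo-4-(methoxymethoxy)benzene | COCOc1ccc(Br)cc1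
F7 | step 9 | ethyl 2-hydroxy-3,5-bis(3-methylbut-2-en-1-yl)-4-(prop-2-en-1-yloxy)benzoate | CCOC(=O)c1cc(CC=C(C)C)c(OCC=C)c(CC=C(C)C)c1O
F8 | step 9 | ethyl 2-(methoxymethoxy)-3,5-bis(3-methylbut-2-en-1-yl)-4-(prop-2-en-1-yloxy)benzoate | CCOC(=O)c1cc(CC=C(C)C)c(OCC=C)c(CC=C(C)C)c1OCOC
F9 | step 9 | N-methoxy-2-(methoxymethoxy)-N-methyl-3,5-bis(3-methylbut-2-en-1-yl)-4-(prop-2-en-1-yloxy)benzamide | CON(C)C(=O)c1cc(CC=C(C)C)c(OCC=C)c(CC=C(C)C)c1OCOC
F10 | step 9 | 2-[4-(methoxymethoxy)phenyl]-1-[2-(methoxymethoxy)-3,5-bis(3-methylbut-2-en-1-yl)-4-(prop-2-en-1-yloxy)phenyl]ethan-1-one | COCOc1ccc(CC(=O)c2cc(CC=C(C)C)c(OCC=C)c(CC=C(C)C)c2OCOC)cc1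
F11 | step 9 | 3-(dimethylamino)-2-[4-(methoxymethoxy)phenyl]-1-[2-(methoxymethoxy)-3,5-bis(3-methylbut-2-en-1-yl)-4-(prop-2-en-1-yloxy)phenyl]prop-2-en-1-one | COCOc1ccc(C(=CN(C)C)C(=O)c2cc(CC=C(C)C)c(OCC=C)c(CC=C(C)C)c2OCOC)cc1
F12 | step 9 | 3-(4-hydroxyphenyl)-6,8-bis(3-methylbut-2-en-1-yl)-7-(prop-2-en-1-yloxy)-4H-chromen-4-one | C=CCOc1c(CC=C(C)C)cc2c(=O)c(-c3ccc(O)cc3)coc2c1CC=C(C)C
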